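**Retrosynthetic overview**
1. The last bonds made are C2'–CH3 (nickel-catalysed exchange of a C2'–SMe group) and O8–CH3. Before that, the biaryl bond C7–C1' is made by a dehydrogenative, sulfonium-tethered [3,3]-sigmatropic coupling of 1,3-dimethylisoquinolin-8-ol with a 2-naphthyl methyl sulfoxide; neither carbon carries a halogen or boron.
2. Enabling feature: the 8-oxygen on the carbocyclic ring of the isoquinoline is ortho to C7 (its only free ortho position, the other being ring-fusion carbon C8a), and the methyl-bearing C2' of the naphthalene is ortho to C1'. With sulfur standing in for the 2'-methyl carbon, O8–C8=C7 and C1'=C2'–S become a hetero-1,5-diene once O and S are joined.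
3. Ring order: the naphthalene is bought (1,8-dimethoxynaphthalene, functionalised at C3 by Ir-catalysed C–H borylation). The pyridine ring of the isoquinoline is closed from an o-alkynyl acetophenone and NH3 (6-endo-dig) before the coupling. No ring is formed afterwards.
4. The sulfur is traceless: it arrives from S-methyl methanethiosulfonate and leaves as methanethiolate when MeMgBr installs the 2'-methyl group.

Key step: step 7

Remark: the target SMILES defines no stereo element; the biaryl axis (three ortho substituents plus the peri C8'–H) should rotate slowly, and the route is planned to give the racemate. Primed locants refer to the naphthalene numbered as in the target (C1' on the axis, C2' methyl, C4' and C5' methoxy).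

**Route**

Step 1
Reactants: 1 1,8-dimethoxynaphthalene
Product: 2 2-(4,5-dimethoxynaphthalen-2-yl)-4,4,5,5-tetramethyl-1,3,2-dioxaborolane
Conditions: B2pin2 (0.6 equiv), [Ir(OMe)(cod)]2 (1.5 mol%), 4,4'-di-tert-butyl-2,2'-bipyridine (3 mol%), THF, 60 °C; excess 1 recovered
Reagents that add atoms: bis(pinacolato)diboron, CC1(C)OB(OC1(C)C)B1OC(C)(C)C(C)(C)O1
Why: Sterically governed Ir-catalysed aromatic C–H borylation (Hartwig–Miyaura type), in which C3 and its symmetry equivalent C6 are the only C–H bonds of 1 with neither an ortho substituent nor a peri neighbour, and the excess of 1 should hold the reaction at the mono-boronate.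

Step 2
Reactants: 2 2-(4,5-dimethoxynaphthalen-2-yl)-4,4,5,5-tetramethyl-1,3,2-dioxaborolane
Product: 3 1,8-dimethoxy-3-(methylsulfanyl)naphthalene
Conditions: MeSO2SMe (1.5 equiv), CuSO4 (10 mol%), 1,10-phenanthroline (10 mol%), CsF (2 equiv), MeOH, 50 °C
Reagents that add atoms: S-methyl methanethiosulfonate, CS(=O)(=O)SC
Why: Copper-catalysed deborylative thiolation of an aryl boronic ester with a thiosulfonate (fluoride-assisted boron-to-copper transmetalation, then sulfur transfer from the electrophilic reagent), a mild ipso exchange that should leave the electron-rich ring untouched.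

Step 3
Reactants: 3 1,8-dimethoxy-3-(methylsulfanyl)naphthalene
Product: 4 1,8-dimethoxy-3-(methanesulfinyl)naphthalene (racemic at sulfur)
Conditions: NaIO4 (1.05 equiv), MeOH/H2O, 0 °C → rt
Reagents that add atoms: sodium periodate, [Na+].[O-]I(=O)(=O)=O
Why: Periodate oxidation of an aryl methyl sulfide should stop at the sulfoxide without attacking the electron-rich naphthalene; the sulfur stereocentre forms as the racemate, which is all the route needs.

Step 4
Reactants: 5 1-(2,6-dihydroxyphenyl)ethan-1-one
Product: 6 2-acetyl-3-hydroxyphenyl trifluoromethanesulfonate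
Conditions: Tf2O (1.05 equiv), pyridine (2 equiv), CH2Cl2, −78 → 0 °C
Reagents that add atoms: trifluoromethanesulfonic anhydride, FC(F)(F)S(=O)(=O)OS(=O)(=O)C(F)(F)F
Why: Mono-O-triflation of a symmetric 2-acylresorcinol, in which the remaining hydroxyl is locked in a hydrogen bond to the acetyl carbonyl after the first sulfonylation and should react much more slowly.

Step 5
Reactants: 6 2-acetyl-3-hydroxyphenyl trifluoromethanesulfonate
Product: 7 1-[2-hydroxy-6-(prop-1-yn-1-yl)phenyl]ethan-1-one
Conditions: propyne (3 equiv, THF solution), PdCl2(PPh3)2 (5 mol%), CuI (10 mol%), Et3N (3 equiv), DMF, 50 °C, sealed tube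
Reagents that add atoms: propyne, CC#C
Why: Sonogashira coupling of an aryl triflate activated by the ortho acetyl group; the chelated phenol is tolerated and sits meta to the new alkyne, so no benzofuran can form.

Step 6
Reactants: 7 1-[2-hydroxy-6-(prop-1-yn-1-yl)phenyl]ethan-1-one
Product: 9 1,3-dimethylisoquinolin-8-ol, via N–H ketimine 8 (not isolated)
Conditions: NH3 (7 M in MeOH, excess), sealed tube, 90 °C
Reagents that add atoms: ammonia, N
Why: Condensation with ammonia gives ketimine 8, whose nitrogen adds to the distal alkyne carbon in a 6-endo-dig hydroamination and tautomerises to the aromatic isoquinoline, the classical isoquinoline synthesis from o-alkynyl aryl carbonyl compounds.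

Step 7
Reactants: 4 1,8-dimethoxy-3-(methanesulfinyl)naphthalene; 9 1,3-dimethylisoquinolin-8-ol
Product: 13 7-[4,5-dimethoxy-2-(methylsulfanyl)naphthalen-1-yl]-1,3-dimethylisoquinolin-8-ol, via trifluoroacetoxysulfonium salt 10 (not isolated), via aryloxysulfonium salt 11 (not isolated), via dienone–thionium salt 12 (not isolated)
Conditions: 9 (1.2 equiv) as its CF3CO2H salt (TFA 1.1 equiv), (CF3CO)2O (2.0 equiv), CH2Cl2, −20 °C → rt; then aq NaHCO3
Reagents that add atoms: none
Why: Trifluoroacetic anhydride O-acylates sulfoxide 4 to sulfonium ion 10, the phenolic oxygen of 9 displaces trifluoroacetate at sulfur (interrupted Pummerer) to give the S–O-linked ion 11, and its O8–C8=C7 / C1'=C2'–S array undergoes a charge-accelerated [3,3]-sigmatropic shift that forms C7–C1' and breaks S–O to give 12, which tautomerises twice to the aromatic biaryl 13. The closest known reaction type is the sulfonium-tethered dehydrogenative coupling of phenols and naphthols with aryl methyl sulfoxides to 2-hydroxy-2'-(methylsulfanyl)biaryls under trifluoroacetic anhydride activation. No ring is closed: the bond forms through a six-membered cyclic transition state whose S–O link is cleaved in the same event, so the tether leaves only the sulfur on C2'. The two sp3 centres of 12 (C7 and C1') vanish on rearomatisation and the new stereogenic axis forms without control, so 13 should be racemic. Regioselectivity rests on the substrate: C7 is the only hydrogen-bearing ortho carbon of the 8-oxygen (the other is ring-fusion C8a, and para C5 is out of reach of the tether), and on the naphthalene the shift should go to C1' and not C3' because only the C1'=C2' bond has high double-bond character and can be used while the second ring stays aromatic. Chemoselectivity needs oxygen attack at sulfur to beat Pummerer or ylide chemistry at the S-methyl group, which is why the basic nitrogen is masked as its trifluoroacetate salt so that no base stronger than trifluoroacetate is present.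

Step 8
Reactants: 13 7-[4,5-dimethoxy-2-(methylsulfanyl)naphthalen-1-yl]-1,3-dimethylisoquinolin-8-ol
Product: 14 7-[4,5-dimethoxy-2-(methylsulfanyl)naphthalen-1-yl]-8-methoxy-1,3-dimethylisoquinoline
Conditions: MeI (1.1 equiv), Cs2CO3 (1.5 equiv), DMF, 0 °C → rt
Reagents that add atoms: iodomethane, CI
Why: Williamson O-methylation of the caesium phenoxide, which should outrun quaternisation of the nitrogen flanked by the 1- and 3-methyl groups (lutidine-like) and S-alkylation of the aryl methyl sulfide.

Step 9
Reactants: 14 7-[4,5-dimethoxy-2-(methylsulfanyl)naphthalen-1-yl]-8-methoxy-1,3-dimethylisoquinoline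
Product: 15 7-(4,5-dimethoxy-2-methylnaphthalen-1-yl)-8-methoxy-1,3-dimethylisoquinoline (target, racemic axis)
Conditions: MeMgBr (3 equiv), NiCl2(PPh3)2 (10 mol%), toluene/THF, 80 °C; then H2O
Reagents that add atoms: methylmagnesium bromide, C[Mg]Br
Why: Nickel-catalysed Kumada-type coupling of an aryl methyl sulfide with a Grignard reagent (Wenkert coupling), in which zerovalent nickel inserts into the aryl C–S bond and transmetalation and reductive elimination replace sulfur by methyl, while aryl methyl ethers should stay inert with a triphenylphosphine-ligated catalyst.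

**Compound list**
1 | 1,8-dimethoxynaphthalene | COc1cccc2cccc(OC)c12 | starting material
2 | 2-(4,5-dimethoxynaphthalen-2-yl)-4,4,5,5-tetramethyl-1,3,2-dioxaborolane | COc1cc(B2OC(C)(C)C(C)(C)O2)cc2cccc(OC)c12 | intermediate
3 | 1,8-dimethoxy-3-(methylsulfanyl)naphthalene | CSc1cc(OC)c2c(OC)cccc2c1 | intermediate
4 | 1,8-dimethoxy-3-(methanesulfinyl)naphthalene (racemic at sulfur) | CS(=O)c1cc(OC)c2c(OC)cccc2c1 | intermediate
5 | 1-(2,6-dihydroxyphenyl)ethan-1-one | CC(=O)c1c(O)cccc1O | starting material
6 | 2-acetyl-3-hydroxyphenyl trifluoromethanesulfonate | CC(=O)c1c(O)cccc1OS(=O)(=O)C(F)(F)F | intermediate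
7 | 1-[2-hydroxy-6-(prop-1-yn-1-yl)phenyl]ethan-1-one | CC#Cc1cccc(O)c1C(C)=O | intermediate
8 | 2-(1-iminoethyl)-3-(prop-1-yn-1-yl)phenol (N–H ketimine) | CC#Cc1cccc(O)c1C(C)=N | intermediate (not isolated)
9 | 1,3-dimethylisoquinolin-8-ol | Cc1cc2cccc(O)c2c(C)n1 | intermediate
10 | (4,5-dimethoxynaphthalen-2-yl)(methyl)(trifluoroacetoxy)sulfonium trifluoroacetate (racemic at sulfur) | C[S+](OC(=O)C(F)(F)F)c1cc(OC)c2c(OC)cccc2c1.[O-]C(=O)C(F)(F)F | intermediate (not isolated)
11 | (4,5-dimethoxynaphthalen-2-yl)[(1,3-dimethylisoquinolin-8-yl)oxy](methyl)sulfonium trifluoroacetate (racemic at sulfur; drawn as the free base at nitrogen, protonated in the flask) | C[S+](Oc1cccc2cc(C)nc(C)c12)c1cc(OC)c2c(OC)cccc2c1.[O-]C(=O)C(F)(F)F | intermediate (not isolated)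
12 | [1-(1,3-dimethyl-8-oxo-7,8-dihydroisoquinolin-7-yl)-4,5-dimethoxynaphthalen-2(1H)-ylidene](methyl)sulfonium trifluoroacetate (transient sp3 centres at C7 and C1', configuration unspecified; drawn as the free base at nitrogen) | C[S+]=C1C=C(OC)c2c(OC)cccc2C1C1C=Cc2cc(C)nc(C)c2C1=O.[O-]C(=O)C(F)(F)F | intermediate (not isolated)
13 | 7-[4,5-dimethoxy-2-(methylsulfanyl)naphthalen-1-yl]-1,3-dimethylisoquinolin-8-ol (racemic axis) | Cc1cc2ccc(-c3c(SC)cc(OC)c4c(OC)cccc34)c(O)c2c(C)n1 | intermediate
14 | 7-[4,5-dimethoxy-2-(methylsulfanyl)naphthalen-1-yl]-8-methoxy-1,3-dimethylisoquinoline (racemic axis) | Cc1cc2ccc(-c3c(SC)cc(OC)c4c(OC)cccc34)c(OC)c2c(C)n1 | intermediate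
15 | 7-(4,5-dimethoxy-2-methylnaphthalen-1-yl)-8-methoxy-1,3-dimethylisoquinoline (racemic axis) | COc1c(-c2c(C)cc(OC)c3c(OC)cccc23)ccc2cc(C)nc(C)c12 | target

**Step count and risks**
Total steps: 9. Longest linear sequence: 6 steps (steps 1, 2, 3, 7, 8, 9 from 1; equally steps 4, 5, 6, 7, 8, 9 from 5).

Steps most likely to fail:

1. Step 7 (key step). Oxygen attack at the activated sulfur may lose out to Pummerer rearrangement or ylide formation at the S-methyl group. The N-protonated phenol may also be too weak a nucleophile, so that the activated sulfoxide is consumed by electrophilic attack on a second electron-rich naphthalene. The fallback makes the axis by cross-coupling; it sets out from 2 and 9 and returns at 15.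
   - Naphthalene partner: Suzuki–Miyaura methylation of 2 (MeI, Pd(PPh3)4, K3PO4, DMF/H2O, 60 °C) should give 1,8-dimethoxy-3-methylnaphthalene F1. Bromination with NBS in MeCN at 0 °C, directed to C1' by the para methoxy and ortho methyl groups, should give 1-bromo-4,5-dimethoxy-2-methylnaphthalene F2. Bromine–lithium exchange (n-BuLi, THF, −78 °C), B(OMe)3 quench and acidic work-up should give (4,5-dimethoxy-2-methylnaphthalen-1-yl)boronic acid F3.
   - Isoquinoline partner: amine-mediated ortho-bromination of 9 (NBS, cat. i-Pr2NH, CH2Cl2, 0 °C) should give 7-bromo-1,3-dimethylisoquinolin-8-ol F4. O-Methylation (MeI, Cs2CO3, DMF) should give 7-bromo-8-methoxy-1,3-dimethylisoquinoline F5.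
   - Coupling: Suzuki–Miyaura coupling of F3 with F5 (Pd2(dba)3, SPhos, K3PO4, toluene/H2O, 100 °C) should give 15 directly.

2. Step 9. Oxidative addition of zerovalent nickel into the C2'–S bond, which is flanked by the isoquinolinyl group, may be slow, and the isoquinoline nitrogen may sequester the catalyst. Forcing conditions risk cleavage of the aryl C–OMe bonds. The fallback reverses the polarity at C2'; it sets out from 14 and returns at 15. Rhodium-catalysed ipso-borylation of the methylsulfanyl group ([Rh(OH)(cod)]2, PCy3, B2pin2, cyclohexane, 80 °C) should give 7-[4,5-dimethoxy-2-(4,4,5,5-tetramethyl-1,3,2-dioxaborolan-2-yl)naphthalen-1-yl]-8-methoxy-1,3-dimethylisoquinoline F6. Suzuki–Miyaura methylation (MeI, Pd(PPh3)4, K3PO4, DMF/H2O, 60 °C) should then give 15.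

3. Step 2. Transmetalation of the pinacol boronate to copper may be slow and protodeboronation may take over. The fallback goes through carbon–oxygen chemistry; it sets out from 2 and returns at 3. Oxidation of the boronate (H2O2, NaOH, THF/H2O, 0 °C) should give 4,5-dimethoxynaphthalen-2-ol F7. Triflation (Tf2O, pyridine, CH2Cl2, 0 °C) should give 4,5-dimethoxynaphthalen-2-yl trifluoromethanesulfonate F8. Palladium-catalysed C–S coupling with NaSMe (Pd2(dba)3, Xantphos, toluene, 100 °C) should then give 3.

**Further compounds**
F1 | step 7 | 1,8-dimethoxy-3-methylnaphthalene | COc1cc(C)cc2cccc(OC)c12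
F2 | step 7 | 1-bromo-4,5-dimethoxy-2-methylnaphthalene | COc1cc(C)c(Br)c2cccc(OC)c12
F3 | step 7 | (4,5-dimethoxy-2-methylnaphthalen-1-yl)boronic acid | COc1cc(C)c(B(O)O)c2cccc(OC)c12
F4 | step 7 | 7-bromo-1,3-dimethylisoquinolin-8-ol | Cc1cc2ccc(Br)c(O)c2c(C)n1
F5 | step 7 | 7-bromo-8-methoxy-1,3-dimethylisoquinoline | Cc1cc2ccc(Br)c(OC)c2c(C)n1
F6 | step 9 | 7-[4,5-dimethoxy-2-(4,4,5,5-tetramethyl-1,3,2-dioxaborolan-2-yl)naphthalen-1-yl]-8-methoxy-1,3-dimethylisoquinoline | Cc1cc2ccc(-c3c(B4OC(C)(C)C(C)(C)O4)cc(OC)c4c(OC)cccc34)c(OC)c2c(C)n1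
F7 | step 2 | 4,5-dimethoxynaphthalen-2-ol | COc1cc(O)cc2cccc(OC)c12
F8 | step 2 | 4,5-dimethoxynaphthalen-2-yl trifluoromethanesulfonate | COc1cc(OS(=O)(=O)C(F)(F)F)cc2cccc(OC)c12
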